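(The readings were generated by integration on assumed constants; scatter was added.)

- Over the first minutes of the beta run the target climbs from 13.4% at 1.33 min to 29.3% at 10.0 min, and the delta and gamma runs trace nearly the same curve.

| flask | starting material | first nucleophile | second nucleophile | protic impurity | remark | time |
|---|---|---|---|---|---|---|
| beta | 0.010 M | 3 equiv | 1.1 equiv | 0.50 mM | run made earlier |  |
| delta | 0.010 M | 3 equiv | 1.1 equiv | 0.25 mM | run made earlier |  |
| gamma | 0.010 M | 3 equiv | 1.1 equiv | 0.38 mM | run made earlier |  |
| Tuesday's | 0.010 M | 3.00 equiv | 1.10 equiv | 0.500 mM | everything together at the start | 30 min |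
| Wednesday's | 0.010 M | 3.00 equiv | 1.10 equiv (fed, over 5.0 min) | 0.500 mM | all else is in the flask from the start; the feed brings no volume worth counting | 30 min |
| Saturday's | 0.010 M | 3.00 equiv | 1.10 equiv (fed, over 20 min) | 0.500 mM | all else is in the flask from the start; the feed brings no volume worth counting | 30 min |
| Thursday's | 0.010 M | 3.00 equiv (fed, over 20 min) | 1.10 equiv | 0.500 mM | all else is in the flask from the start; the feed brings no volume worth counting | 30 min |
| Friday's | 0.010 M | 3.00 equiv | 1.10 equiv (in portions, 4, over 20 min) | 0.500 mM | first portion at the start, last at 20 min | 30 min |

- beta (time / min: other capture product / %, target / %): 1.33: 4.6, 13.4; 2.50: 7.3, 21.1; 5.00: 9.0, 26.3; 10.0: 8.9, 29.3; 20.0: 8.8, 28.5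
- delta (time / min: other capture product / %, target / %): 1.33: 4.5, 13.6; 2.50: 7.3, 21.2; 5.00: 8.2, 26.7; 10.0: 9.3, 29.5; 20.0: 9.0, 29.2
- gamma (time / min: other capture product / %, target / %): 1.50: 4.7, 16.1; 5.00: 8.4, 26.8; 8.00: 8.8, 28.0; 12.0: 8.6, 28.8; 20.0: 9.0, 28.9

(readings scatter by 0.3 percentage points)



- which flask leads in amount of other capture product, in percent of the starting material charged ("all alike" within 1.5 percentage points) (Tuesday's / Wednesday's / Saturday's / Thursday's / Friday's / all alike)
- how much other capture product is there at the end, in percent of the starting material charged: Tuesday's
- how much other capture product is there at the end, in percent of the starting material charged: Wednesday's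
- how much other capture product is there at the end, in percent of the starting material charged: Saturday's
- how much other capture product is there at the end, in percent of the starting material charged: Thursday's
- how much other capture product is there at the end, in percent of the starting material charged: Friday's

- Taking the beta value at 10.0 min as the plateau, the target at 2.50 min gives a first-order constant of 0.509 min⁻¹ for the turnover of starting material, a reading with the runs' scatter.
- Multiplied by the feed time 20 min, it gives 10.2, the dose number N of Saturday's flask: the feed time counted in lives of the starting material.
- During a first-order turnover, a nucleophile fed steadily and not used up stands, averaged over that turnover, at the fraction f of its full level, where f is one minus e to the minus N, over N.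
- This reckoning gives f = 0.0982 for Saturday's and, with N = 2.55, f = 0.362 for Wednesday's.
- The readings do not name each product's partner, and N cannot either, so one number is not enough.
- There is a weak hint in the beta run: from 5.00 min to 20.0 min the target gains while the other capture product reads 9.0%, then 8.8%. This reckoning commits, unproven, to the second nucleophile, the smaller charge, as partner of the other capture product, and to the first nucleophile as partner of the target.
- The uncaptured share of the beta run at 20.0 min, 62.7%, is larger than the captured one, so this reckoning lets the share of other capture product follow [second nucleophile].
- Tuesday's flask, charged like the beta run, is reckoned at that run's 8.8%. The other reckoned values are 3.18% for Wednesday's, 0.864% for Saturday's and 2.20% for Friday's, where 96.6% of the turnover is reckoned to fall before the second portion.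
- In Thursday's flask this reckoning shrinks the target by Saturday's f and spreads the freed share, which gives 11.8%, the highest reckoned value.
- The forecast differs: Saturday's leads, with 9% for Tuesday's, 11.3% for Wednesday's, 12.1% for Saturday's, 4% for Thursday's and 11.6% for Friday's. Its ground: “Delaying the second nucleophile removes a competitor, so other product rises”.
- The flasks give 8.98% for Tuesday's, 3.66% for Wednesday's, 1.03% for Saturday's, 12.0% for Thursday's and 2.50% for Friday's, so Thursday's leads.

    intermediate → solvolysis product (k = 12.9 min⁻¹)
    second nucleophile + intermediate → other capture product (k = 483 L mol⁻¹ min⁻¹)
    first nucleophile + intermediate → target (k = 218 L mol⁻¹ min⁻¹)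
    starting material → intermediate (k = 0.506 min⁻¹)
    starting material + protic impurity → quenched substrate (k = 37.2 L mol⁻¹ min⁻¹)
    second nucleophile ⇌ dormant form (K = 2.00, k = 3.19 min⁻¹)

- With N = 10.2, Saturday's flask has half of its starting-material turnover up to 30 min done by 1.34 min, far earlier than the end of the 20 min feed, and it gives 1.03% against the reckoned 0.864%.
- The intermediate's half-life by solvolysis in Saturday's flask at 1.34 min, 0.054 min, is much shorter than that time, so starting material → intermediate is the rate-limiting step there.
- The neighbour of Saturday's flask with 0.025 M of starting material is reckoned with the same N = 10.2 and with [second nucleophile] scaled by the charge, giving 2.16%. The computed neighbour gives 1.76%, with 51.8% of target.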